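The data were computed for substances that don't exist; the scatter is artificial.

I decided to read both earlier runs in molar rather than in percent, and to ask one question of each new flask: does its solid outlast the time?

| flask | solid substrate | remark | time |
|---|---|---|---|
| violet | 1.1 M | run made earlier |  |
| teal | 2.4 M | run made earlier |  |
| spring | 0.80 M |  | 5.0 h |
| winter | 1.2 M |  | 5.0 h |
| summer | 2.0 M |  | 5.0 h |

| run | time / h | product / % | solid substrate / % |
|---|---|---|---|
| violet | 0.417 | 0 | 90.9 |
| violet | 0.667 | 1.2 | 87.5 |
| violet | 1.00 | 2.6 | 80.4 |
| violet | 1.33 | 2.9 | 76.1 |
| violet | 2.00 | 7.7 | 64.9 |
| violet | 3.00 | 13.3 | 48.0 |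
| violet | 5.00 | 31.2 | 20.2 |
| teal | 0.250 | 0 | 98.7 |
| teal | 0.833 | 0 | 92.0 |
| teal | 1.33 | 2.4 | 88.9 |
| teal | 2.00 | 2.6 | 84.3 |
| teal | 3.00 | 6.2 | 76.7 |
| teal | 4.00 | 9.9 | 68.9 |
| teal | 5.00 | 14.3 | 63.1 |

(scatter of a reading: 1 percentage point)

- given per volume of solution although it is solid: solid substrate
- reactions considered so far: starting material -> product; solid substrate <-> starting material
- at the start none of the solid substrate is in solution
- "hardly changes" means that all values lie within two and a half points (for a concentration: within two and a half percent of the largest)

1. [product] at the end for spring, winter, summer, in this order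
2. how the row runs (rises all the way / falls, then rises / hardly changes / falls all the way / rises, then falls)

By the last reading, violet had lost solid substrate at a mean 0.176 M h⁻¹ and teal at 0.177 M h⁻¹, though teal's charge was twice violet's. Their product readings were 31.2 % and 14.3 % of the charge, yet in molar they read 0.343 M and 0.343 M. I therefore read the solid as a reservoir feeding starting material at a rate r that is zero order in solid, and I took teal's mean as r. I called the charge c and defined the lifetime of the charge, τ = c/r.

Two extreme flasks can be solved in the head. If τ is far longer than the time, each flask holds solid throughout and receives the same feed, so product is the same molar amount as in violet and teal and the row is flat. If τ is close to nothing, the charge is in solution at once, a first-order step converts the same percent of each flask, and the row climbs by a factor of 2.50 from spring to summer. By this reckoning, violet (6.21 h) and teal (13.6 h) both outlasted 5.0 h, and their readings agreed in molar, so I placed them on the side of the first extreme, though violet's lifetime was not far beyond the time. For the new flasks: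

τ(spring) = 0.80 M / r = 4.52 h

τ(winter) = 1.2 M / r = 6.78 h

τ(summer) = 2.0 M / r = 11.3 h

Winter and summer outlast the time, so I expected about 0.343 M from each. Spring falls short by 0.480 h, so in this reckoning its feed stops for the last 9.60 % of the time. I put spring just under the others and called the row flat.

The forecast gave 0.338 M, 0.343 M and 0.343 M, a row that hardly changes, reasoning that “with solid present throughout, product at 5 h does not depend on the charge”.

The flasks gave 0.322 M, 0.325 M and 0.325 M, a row that hardly changes.

    starting material → product (k = 0.190 h⁻¹)
    solid substrate ⇌ starting material, rate k2*(cs2 - [starting material]) while solid is left; crystals form when [starting material] > cs2 (solubility = 1.80 M, k = 0.120 h⁻¹)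

Spring, with a reckoned lifetime of 4.52 h, held 0 % solid substrate at 5.00 h, with 59.7 % of its charge standing as starting material. For winter, with t the time, the lifetime of 6.78 h gives a share 1 − t/τ = 26.3 % of the charge undissolved, and winter held 27.1 % solid substrate at 5.00 h.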